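If this run is repeated, the thing to watch is where a unit of catalyst spends its time on one lap of the cycle.

    E → L (k1 = 2.0 × 10⁻⁴ min⁻¹)
    Q.E.X → D (k2 = 0.049 min⁻¹)
    D → X + G (k3 = 0.049 min⁻¹)
    E + X → E.X (k4 = 0.063 M⁻¹ min⁻¹)
    Q + E.X → Q.E.X (k5 = 0.47 M⁻¹ min⁻¹)

Q 0.097 M; E 0.388 M; X 1.8 mM

- the form that holds most of the catalyst when 50% of the Q are converted (X / Q.E.X / E.X / D)
- its share of the catalyst then
- apparent order in X when 50% of the Q are converted (percent change of the rate of making G for one percent more X charged)

Each form waits the reciprocal of its rate per catalyst, and the lap time is the sum of the waits. While the forms keep step, a form's share of the catalyst is its wait over the lap, and G is made at the catalyst charged over the lap. I solve the two ends and join them.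

At the charge:

X 40.9 min, E.X 21.9 min, Q.E.X 20.4 min, D 20.4 min; lap 104 min

X would hold 39.5%. But [E] does not stay put: its decay has a mean life of 83.3 h. At the starting rate, 50% conversion takes 46.6 h, and the lap is far shorter than that, so the forms do keep step.

At the far end, [Q] is 0.0485 M, and decay plus turnover leave [E] at 0.173 M, so the lap is 176 min. Then my time was too short. The mean of the two laps gives:

time 62.8 h

Objection: E used early would have decayed anyway, so I weight the turnover loss by survival over the mean elapsed time:

[E] = 0.149 M

X 106 min, E.X 43.9 min

The lap time at 50% conversion, the sum of the waits, is 191 min. So X is the resting state, with 55.7%, the longest wait of the lap. A straight mean may run long, which would put this share high.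

For the order, I take it at first that one percent more X shortens the time to the same conversion by about one percent, so that [E] keeps about 0.754 percent more. The rate feels that through the share of X, which gives 1.42. Objection: the saved E itself shortens the run. Taking the mean share 47.6% on half the saving raises the [E] response to 0.919, and the order to 1.51.

The forecast, made from the problem alone, says X at 55% and puts the order at 1.53, the order on the ground that “More X means less time for E to decay”.

The simulation reaches 50% conversion after 60.8 h with X at 54.9% and an order of 1.5, and that share exceeds the 45.1% of the other forms together, just as my wait of X, 106 min of the 191 min lap, exceeds the other waits together. At 50.0 h, the [E] and [Q] of the flask give a wait of X of 87.2 min in a lap of 167 min, which is 52.2%, and the flask then holds 52.3% of its catalyst as X.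

(The numbers of this flask were set for the occasion; the flask was simulated.)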